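**Plan**
- Retrosynthesis first removes the two O‑methyl groups (O on C4 and C6), then cuts the ring bond between the benzoyl‑bearing C1 and a neighbouring oxygenated ring carbon. This opens the ring to a linear benzoyl‑capped 3,5,7‑triketo ester that already carries both prenyl groups.
- The feature that allows this: the benzene ring has oxygen on C2, C4 and C6 and carbon substituents on C1 (benzoyl), C3 and C5 (prenyl), which is the pattern of a folded chain with a carbonyl on every second carbon.
- The chain is cut between its prenyl‑bearing C4 and the C3 ketone. The fragments are a γ‑prenylated benzoylacetone (as its bis‑silyl enol ether) and the acid chloride of monomethyl prenylmalonate. Both prenyl C–C bonds come from prenyl bromide.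
- Forward: two three‑step branches, fragment union, magnesium‑mediated Claisen closure of the only ring, then selective di‑O‑methylation.
- Stereochemistry: the target has none. The α‑carbonyl stereocentres of the intermediates are racemic or epimeric and disappear on aromatisation.

Key step: step 8

Remark: the target has no stereocentre and no stereogenic double bond, so the "single enantiomer" requirement is met trivially. Compounds 8–11 are racemic or epimeric (and partly enolised) at carbons that become sp2 in step 8. The enol‑ether double‑bond geometries of 4, 5 and 10 are of no consequence and are written without descriptors.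

**Step 1**
Reactants: 1 benzoylacetone (1‑phenylbutane‑1,3‑dione); 2 prenyl bromide (1‑bromo‑3‑methylbut‑2‑ene)
Product: 3 7‑methyl‑1‑phenyloct‑6‑ene‑1,3‑dione
Conditions: LDA (2.1 equiv), THF, 0 °C; then 2 (1.0 equiv), 0 °C → rt; aq NH4Cl
Reagents that add atoms: none
Why: Double deprotonation gives the diketone dianion, whose terminal methyl‑derived carbanion is far more nucleophilic than the central enolate carbon, so the primary allylic bromide should alkylate only that carbon by SN2 (γ‑alkylation of a 1,3‑diketone dianion).

**Step 2**
Reactants: 3 7‑methyl‑1‑phenyloct‑6‑ene‑1,3‑dione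
Product: 4 7‑methyl‑1‑phenyl‑3‑(trimethylsilyloxy)octa‑2,6‑dien‑1‑one
Conditions: TMSCl (1.6 equiv), Et3N (1.5 equiv), toluene, 20 °C; filter, concentrate
Reagents that add atoms: chlorotrimethylsilane, C[Si](C)(C)Cl
Why: O‑silylation of the enolised β‑diketone with TMSCl/Et3N is the standard first stage toward a 1,3‑bis(silyloxy)diene, and the O1‑silylated regioisomer, if formed, converges on the same diene in the next step.

**Step 3**
Reactants: 4 7‑methyl‑1‑phenyl‑3‑(trimethylsilyloxy)octa‑2,6‑dien‑1‑one
Product: 5 7‑methyl‑1‑phenyl‑1,3‑bis(trimethylsilyloxy)octa‑1,3,6‑triene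
Conditions: LDA (1.2 equiv), THF, −78 °C; TMSCl (1.3 equiv), −78 → 20 °C; hexane, filter under argon, use crude
Reagents that add atoms: chlorotrimethylsilane, C[Si](C)(C)Cl
Why: LDA removes a γ‑proton (C4–H) of the β‑silyloxy enone to give an extended dienolate that TMSCl traps on oxygen, the usual kinetic deprotonation/O‑silylation route to 1,3‑bis(silyl enol ethers) of 1,3‑diketones.

**Step 4**
Reactants: 6 dimethyl malonate; 2 prenyl bromide
Product: 7 dimethyl 2‑(3‑methylbut‑2‑enyl)malonate
Conditions: NaH (1.0 equiv), 6 (1.5 equiv), THF, 0 °C; then 2 (1.0 equiv), 0 °C → rt; distil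
Reagents that add atoms: none
Why: This is a malonic ester alkylation by SN2 at the primary allylic carbon, and the excess of malonate should suppress dialkylation.

**Step 5**
Reactants: 7 dimethyl 2‑(3‑methylbut‑2‑enyl)malonate
Product: 8 2‑(methoxycarbonyl)‑5‑methylhex‑4‑enoic acid (monomethyl prenylmalonate, racemic)
Conditions: KOH (1.0 equiv), MeOH, 0 °C → rt; then cold 1 M HCl to pH 2, extract
Reagents that add atoms: potassium hydroxide, [K+].[OH-]
Why: One equivalent of hydroxide cleaves one of the two equivalent esters and the resulting carboxylate charge protects the second ester (mono‑saponification of a malonic diester), while cold acidification avoids decarboxylation.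

**Step 6**
Reactants: 8 2‑(methoxycarbonyl)‑5‑methylhex‑4‑enoic acid
Product: 9 methyl 2‑(chlorocarbonyl)‑5‑methylhex‑4‑enoate (racemic)
Conditions: (COCl)2 (1.2 equiv), cat. DMF, CH2Cl2, 0 °C → rt; evaporate, use crude
Reagents that add atoms: oxalyl chloride, O=C(Cl)C(Cl)=O
Why: Vilsmeier‑type activation with oxalyl chloride and catalytic DMF forms the acid chloride at or below room temperature with only gaseous by‑products, conditions under which the ester and the trisubstituted alkene should survive and the malonic half‑acid should not decarboxylate.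

**Step 7**
Reactants: 5 7‑methyl‑1‑phenyl‑1,3‑bis(trimethylsilyloxy)octa‑1,3,6‑triene; 9 methyl 2‑(chlorocarbonyl)‑5‑methylhex‑4‑enoate
Product: 11 methyl 2,4‑bis(3‑methylbut‑2‑enyl)‑3,5,7‑trioxo‑7‑phenylheptanoate (epimers and enol forms), via C7 trimethylsilyl enol ether of the triketo ester 10 (not isolated)
Conditions: 5 (1.5 equiv), 9 (1.0 equiv), CH2Cl2, −78 → 20 °C; then cold 0.5 M HCl/THF, short silica filtration, use promptly
Reagents that add atoms: none
Why: The bis(silyl enol ether) is a neutral equivalent of the diketone dianion and should be acylated by the acid chloride at its terminal carbon with loss of TMSCl (vinylogous Mukaiyama‑type C‑acylation of a 1,3‑bis(silyloxy)diene), without base, so the acidic malonyl C–H of 9 does not interfere, and mild aqueous acid then cleaves the remaining silyl enol ether.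

**Step 8**
Reactants: 11 methyl 2,4‑bis(3‑methylbut‑2‑enyl)‑3,5,7‑trioxo‑7‑phenylheptanoate
Product: 12 2,4,6‑trihydroxy‑3,5‑bis(3‑methylbut‑2‑enyl)benzophenone
Conditions: Mg(OMe)2 (5 equiv, from Mg and MeOH), MeOH, rt → reflux; then ice‑cold 1 M HCl, EtOAc
Reagents that add atoms: none
Why: Magnesium methoxide turns the tri‑β‑carbonyl chain into a chelated polyenolate in which the doubly activated C6 methylene, flanked by the benzoyl and C5 carbonyls, adds to the C1 ester carbonyl; methoxide is expelled and the cyclohexane‑1,3,5‑trione formed tautomerises to the hexasubstituted phloroglucinol. The closest known reaction type is the magnesium‑methoxide‑mediated intramolecular Claisen (Dieckmann‑type) cyclisation of 7‑aryl‑3,5,7‑trioxoheptanoates and their pyranone equivalents to acylphloroglucinols. The one ring is closed by a 6‑exo‑trig acyl substitution that forms the C6–C1 bond, and since benzoyl and both prenyl groups already sit on the chain, no regiochemical question arises on the ring. No stereocentre is formed, and the epimeric C2 and C4 centres become sp2 carbons. The step needs C‑acylation by C6 in preference to aldol closure of C2 onto the benzoyl ketone, O‑lactonisation to the 2‑pyranone and retro‑Claisen cleavage: the C2 prenyl group makes the aldol adduct quaternary and unable to aromatise so it reverts, methoxide reopens the pyranone, and magnesium chelation shields the ketones from methoxide, leaving the aromatic phenoxide as the only irreversible exit.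

**Step 9**
Reactants: 12 2,4,6‑trihydroxy‑3,5‑bis(3‑methylbut‑2‑enyl)benzophenone
Product: 13 2‑hydroxy‑4,6‑dimethoxy‑3,5‑bis(3‑methylbut‑2‑enyl)benzophenone (target, CNP0230472.0)
Conditions: Me2SO4 (2.1 equiv), K2CO3 (3 equiv), acetone, reflux
Reagents that add atoms: dimethyl sulfate, COS(=O)(=O)OC
Why: Williamson‑type phenol O‑methylation with two equivalents of dimethyl sulfate should etherify the para hydroxyl and one of the two equivalent ortho hydroxyls, while the last ortho hydroxyl, held in a six‑membered hydrogen bond to the benzoyl carbonyl, is too weakly acidic and nucleophilic to react, as in the standard preparation of 2‑hydroxy‑4,6‑dimethoxy aryl ketones from acylphloroglucinols.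

**Compound list**
1 | benzoylacetone (1‑phenylbutane‑1,3‑dione) | CC(=O)CC(=O)c1ccccc1 | starting material
2 | prenyl bromide (1‑bromo‑3‑methylbut‑2‑ene) | CC(C)=CCBr | starting material
3 | 7‑methyl‑1‑phenyloct‑6‑ene‑1,3‑dione | CC(C)=CCCC(=O)CC(=O)c1ccccc1 | intermediate
4 | 7‑methyl‑1‑phenyl‑3‑(trimethylsilyloxy)octa‑2,6‑dien‑1‑one | CC(C)=CCCC(O[Si](C)(C)C)=CC(=O)c1ccccc1 | intermediate
5 | 7‑methyl‑1‑phenyl‑1,3‑bis(trimethylsilyloxy)octa‑1,3,6‑triene | CC(C)=CCC=C(O[Si](C)(C)C)C=C(O[Si](C)(C)C)c1ccccc1 | intermediate
6 | dimethyl malonate | COC(=O)CC(=O)OC | starting material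
7 | dimethyl 2‑(3‑methylbut‑2‑enyl)malonate | COC(=O)C(CC=C(C)C)C(=O)OC | intermediate
8 | 2‑(methoxycarbonyl)‑5‑methylhex‑4‑enoic acid (racemic) | COC(=O)C(CC=C(C)C)C(=O)O | intermediate
9 | methyl 2‑(chlorocarbonyl)‑5‑methylhex‑4‑enoate (racemic) | COC(=O)C(CC=C(C)C)C(Cl)=O | intermediate
10 | methyl 2,4‑bis(3‑methylbut‑2‑enyl)‑3,5‑dioxo‑7‑phenyl‑7‑(trimethylsilyloxy)hept‑6‑enoate (not isolated) | COC(=O)C(CC=C(C)C)C(=O)C(CC=C(C)C)C(=O)C=C(O[Si](C)(C)C)c1ccccc1 | intermediate
11 | methyl 2,4‑bis(3‑methylbut‑2‑enyl)‑3,5,7‑trioxo‑7‑phenylheptanoate (epimers and enol forms) | COC(=O)C(CC=C(C)C)C(=O)C(CC=C(C)C)C(=O)CC(=O)c1ccccc1 | intermediate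
12 | 2,4,6‑trihydroxy‑3,5‑bis(3‑methylbut‑2‑enyl)benzophenone | CC(C)=CCc1c(O)c(CC=C(C)C)c(O)c(C(=O)c2ccccc2)c1O | intermediate
13 | 2‑hydroxy‑4,6‑dimethoxy‑3,5‑bis(3‑methylbut‑2‑enyl)benzophenone | COc1c(CC=C(C)C)c(O)c(C(=O)c2ccccc2)c(OC)c1CC=C(C)C | target

**Step count and risks**
Total step count: 9. Longest linear sequence: 6 steps (steps 1, 2, 3, 7, 8, 9, or equally 4, 5, 6, 7, 8, 9).

Steps most likely to fail:

1. Step 8 (ring closure). The doubly branched polyketone may fragment by retro‑Claisen attack of methoxide or stall at the pyranone stage. The ortho‑prenyl phenol may also cyclise to a chroman if the acidic work‑up is too harsh. Fallback: set out from prenyl bromide 2 and build the ring from a preformed arene. Friedel–Crafts benzoylation of commercial phloroglucinol (benzene‑1,3,5‑triol) with benzoyl chloride and AlCl3 in nitrobenzene should give 2,4,6‑trihydroxybenzophenone F1. Double C‑prenylation of F1 at its two free ring positions with 2 (2.2 equiv) in cold aqueous KOH should then give 12, where the route is rejoined. O‑prenylated and geminally diprenylated by‑products would have to be separated.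

2. Step 7 (fragment union). Elimination of HCl from the α‑branched malonyl chloride to a ketene, O‑acylation or attack through the central diene carbon, and premature desilylation of the moisture‑sensitive diene may all erode the C‑acylation. Fallback: set out from 3 and introduce the ester carbon last. The dilithio dianion of 3 (LDA, THF, 0 °C) is acylated at C4 with methyl 5‑methylhex‑4‑enoate (γ‑acylation of a diketone dianion by an aliphatic ester) to give 9‑methyl‑4‑(3‑methylbut‑2‑enyl)‑1‑phenyldec‑8‑ene‑1,3,5‑trione F2. Its trianion (excess LDA, THF) is carboxylated with CO2 at the terminal, most basic carbon to give 2,4‑bis(3‑methylbut‑2‑enyl)‑3,5,7‑trioxo‑7‑phenylheptanoic acid F3. Brief treatment of F3 with diazomethane in ether at 0 °C should give 11, where the route is rejoined.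

3. Step 9 (selective methylation). Over‑methylation of the hydrogen‑bonded hydroxyl, or C‑methylation with dearomatisation at a prenyl‑bearing carbon, may compete with the desired double O‑methylation. Fallback: set out from 12 and rely on chelation‑controlled cleavage instead of chelation‑controlled protection. Exhaustive O‑methylation (excess Me2SO4, K2CO3, acetone, prolonged reflux) gives 2,4,6‑trimethoxy‑3,5‑bis(3‑methylbut‑2‑enyl)benzophenone F4. Magnesium iodide etherate in toluene/ether then coordinates the ketone and should cleave only one of the two equivalent ortho methyl ethers, giving 13 directly.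

**Further compounds**
F1 | step 8 | 2,4,6‑trihydroxybenzophenone | O=C(c1ccccc1)c1c(O)cc(O)cc1O
F2 | step 7 | 9‑methyl‑4‑(3‑methylbut‑2‑enyl)‑1‑phenyldec‑8‑ene‑1,3,5‑trione | CC(C)=CCCC(=O)C(CC=C(C)C)C(=O)CC(=O)c1ccccc1
F3 | step 7 | 2,4‑bis(3‑methylbut‑2‑enyl)‑3,5,7‑trioxo‑7‑phenylheptanoic acid | OC(=O)C(CC=C(C)C)C(=O)C(CC=C(C)C)C(=O)CC(=O)c1ccccc1
F4 | step 9 | 2,4,6‑trimethoxy‑3,5‑bis(3‑methylbut‑2‑enyl)benzophenone | COc1c(CC=C(C)C)c(OC)c(C(=O)c2ccccc2)c(OC)c1CC=C(C)C
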